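The numbers of this flask were set for the occasion; the flask was simulated.

Decide first to count passes through the catalyst, not seconds.

D 2.0 M; Q 0.100 M; E 4.0 mM

- the form that holds most of the catalyst when 50% of the D are converted (what has only dissolved counts as not reacted) (X / G.E / G.E.Q / E)
- its share of the catalyst then

- given per volume of solution although it is solid: D
- at the start none of D is in solution
- what has only dissolved of D counts as not reacted
- charge of D (flask): 2.0 M

    D ⇌ G, rate k1*(cs1 - [G]) while solid is left; crystals form when [G] > cs1 (cs1 = 0.20 M, k1 = 0.152 s⁻¹)
    X ⇌ E + J (K2 = 0.861 M, k2 = 75.5 s⁻¹)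
    G.E + Q → G.E.Q (k3 = 5.33 M⁻¹ s⁻¹)
    G + E → G.E (k4 = 30.7 M⁻¹ s⁻¹)
    G.E → X (k5 = 198 s⁻¹)

G.E has two exits. It goes on to X at 198 s⁻¹, or Q captures it at 0.53 s⁻¹ per G.E with [Q] as charged. The capture has no way back in the scheme. So take the exit ratio N, the passes of G.E to X per capture by Q, which is a turnover number. Set against it T, the J demanded per catalyst charged.

N = 198 s⁻¹ / (5.33 M⁻¹ s⁻¹ × 0.100 M) = 371, so lg N = 2.57

T = 50% × 2.0 M / 4.0 mM = 250, so lg T = 2.40

lg(T/N) = −0.170, so the captured share is 67.3%

J counts the passes well enough, because X cannot hold more than the catalyst charged, far less than the J demanded. I reckon N with [Q] as charged, and the captured 2.69 mM is far less than the Q charged. My answer is G.E.Q, since its share exceeds that of the other forms together.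

Now take the neighbouring flask, the same but with twice the E. By my reckoning it makes the same J at this conversion with the same N, so it loses the same 2.69 mM. That is a third of its catalyst. So I reckon 1.31 mM outside G.E.Q for this flask and 5.31 mM for the neighbour, which is 4.06 times as much.

The forecast says G.E.Q at 66%. Its ground is that product build-up “only slows the cycle and does not change this partition”. My figure stands 1.3 percentage points above it.

The flask gives G.E.Q at 66.2%, with X at 18.4%, E at 15.0% and G.E at 0.411%.

In this flask at 15.3 s, G.E passes to X 370 times as fast as to G.E.Q, beside an N of 371, and the share of G.E.Q lies 1.1 points below the 67.3% that N gave. By N the neighbouring flask with twice the E keeps 4.06 times as much catalyst outside G.E.Q, and its rate is less than that, 3.00 times this flask's.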